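**Retrosynthetic overview**

- The prenyl ketone is made last from a C9' carboxyl group. C9'–C10' comes from acylation of a prenyl sulfone anion, and C8' from Ru-catalysed asymmetric hydrogenation of an (E)-2-methyl-2-enoic acid, itself made by oxidising the terminal E-methyl group of the side chain.
- The strategy rests on one feature: the dihydropyran ring is fused to the benzene ring through the neighbouring carbons C4a and C8a, and C8 on the far side of C8a carries a methyl group. The four-atom unit C4–C3–C2–O1 can therefore be laid across the one free ortho C–H and the iodine-bearing carbon of a 2-methyl aryl iodide. This cuts C4–C4a and O1–C8a.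
- The two pieces are an enantiopure 2,2-disubstituted oxetane (farnesol; Sharpless epoxidation sets C2; reductive opening, tosylation, ring closure) and the silyl ether of 4-iodo-3-methylphenol.
- Ring order: the benzene ring is bought; the dihydropyran ring is the only ring formed, in step 6.

Key step: step 6

Remark: side-chain carbons carry primed locants (C1' on chroman C2 out to C12'). In step 10 the (S)-configured ligand is assumed to give the (S)-acid, as it does with tiglic acid; the antipodal ligand is used if the first batch shows the opposite sense.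

**Route**

Step 1
Reactants: 1 (2E,6E)-farnesol
Product: 2 [(2R,3R)-3-methyl-3-[(3E)-4,8-dimethylnona-3,7-dien-1-yl]oxiran-2-yl]methanol
Conditions: Ti(Oi-Pr)4 (cat.), D-(−)-diethyl tartrate (cat.), t-BuOOH, 4 Å MS, CH2Cl2, −20 °C
Reagents that add atoms: tert-butyl hydroperoxide, CC(C)(C)OO
Why: Sharpless asymmetric epoxidation is directed by the allylic hydroxyl, so only the C2=C3 alkene reacts, and the D-(−)-tartrate ligand should deliver oxygen to the face that gives the (2R,3R)-epoxide, whose C3 becomes C2 of the chroman.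

Step 2
Reactants: 2 (2R,3R)-2,3-epoxyfarnesol
Product: 3 (3R,6E)-3,7,11-trimethyldodeca-6,10-diene-1,3-diol
Conditions: NaAlH2(OCH2CH2OMe)2, THF, 0 °C
Reagents that add atoms: none
Why: Regioselective reductive opening of a 2,3-epoxy alcohol, in which the aluminium alkoxide at C1 delivers hydride to the less substituted C2, so the C3–O bond and its configuration are kept.

Step 3
Reactants: 3 (R)-1,3-diol
Product: 4 (3R,6E)-3-hydroxy-3,7,11-trimethyldodeca-6,10-dien-1-yl 4-methylbenzenesulfonate
Conditions: TsCl, Et3N, DMAP (cat.), CH2Cl2, 0 °C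
Reagents that add atoms: p-toluenesulfonyl chloride, Cc1ccc(cc1)S(Cl)(=O)=O
Why: Selective sulfonylation, since the primary hydroxyl reacts far faster than the hindered tertiary one.

Step 4
Reactants: 4 hydroxy tosylate
Product: 5 (2R)-2-methyl-2-[(3E)-4,8-dimethylnona-3,7-dien-1-yl]oxetane
Conditions: KOt-Bu, THF, 0 °C to rt
Reagents that add atoms: none
Why: Intramolecular Williamson etherification (4-exo-tet) in which the tertiary alkoxide displaces the primary tosylate, so the stereocentre, which carries the nucleophile, is untouched.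

Step 5
Reactants: 6 4-iodo-3-methylphenol
Product: 7 (4-iodo-3-methylphenoxy)triisopropylsilane
Conditions: TIPSCl, imidazole, DMF, rt
Reagents that add atoms: chlorotriisopropylsilane, CC(C)[Si](Cl)(C(C)C)C(C)C
Why: Silyl ether protection of the phenol gives a hindered ether that should tolerate carbonate, carbanions and single-electron reduction later on.

Step 6
Reactants: 5 (R)-oxetane; 7 (4-iodo-3-methylphenoxy)triisopropylsilane
Product: 9 triisopropyl{[(2R)-2,8-dimethyl-2-[(3E)-4,8-dimethylnona-3,7-dien-1-yl]-3,4-dihydro-2H-chromen-6-yl]oxy}silane, via lithium iodoalkoxide 8 (not isolated)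
Conditions: Pd(OAc)2 (10 mol %), XPhos (20 mol %), norbornene, LiI (30 mol %), K2CO3, anhydrous MeCN, 80 °C
Reagents that add atoms: none
Why: Proposed new method: zerovalent palladium adds to the C–I bond of 7, norbornene inserts and the single free ortho C–H is palladated to the aryl–norbornyl palladacycle of divalent palladium, while LiI reversibly opens the lithium-activated oxetane at its unhindered CH2 to the γ-iodo alkoxide 8, whose primary C–I bond adds to the palladacycle in SN2 fashion (tetravalent palladium) before reductive elimination forms C4–C4a. With both ortho positions then filled, norbornene is expelled by β-carbon elimination and the tethered tertiary alkoxide replaces iodide on divalent palladium to give a seven-membered oxapalladacycle. C(aryl)–O reductive elimination forms O1–C8a and closes the six-membered dihydropyran ring by intramolecular aryl etherification, a tertiary alkoxide having no β-hydrogen to lose. The nearest established reactions are the palladium/norbornene annulation of aryl iodides with epoxides, which gives 2,3-dihydrobenzofurans, and ortho-alkylation/ipso-amination with haloalkyl amines; an oxetane has not been shown to give a chroman this way. No stereocentre is created, because the oxygen stays bonded to C2 throughout and C2 keeps the R configuration from step 1. The step needs ortho/ipso site selectivity, which the C8 methyl group secures by blocking the second ortho position, and opening at CH2 and not at the quaternary carbon, which the SN2 iodide opening under only mild Lewis acidity secures.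

Step 7
Reactants: 9 silyl-protected chroman diene
Product: 10 (2E,6E)-2,6-dimethyl-9-[(2R)-2,8-dimethyl-6-(triisopropylsilyloxy)chroman-2-yl]nona-2,6-dien-1-ol
Conditions: SeO2 (cat.), t-BuOOH, salicylic acid (cat.), CH2Cl2, 0 °C to rt
Reagents that add atoms: tert-butyl hydroperoxide, CC(C)(C)OO
Why: Selenium dioxide allylic oxidation (ene reaction, then [2,3]-sigmatropic shift) should attack the E-methyl group of the terminal trisubstituted alkene, the most accessible allylic site of the chain, and give the (E)-allylic alcohol.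

Step 8
Reactants: 10 allylic alcohol
Product: 11 (2E,6E)-2,6-dimethyl-9-[(2R)-2,8-dimethyl-6-(triisopropylsilyloxy)chroman-2-yl]nona-2,6-dienal
Conditions: MnO2, CH2Cl2, rt
Reagents that add atoms: none
Why: MnO2 oxidises allylic alcohols selectively to enals without affecting the alkenes, the silyl ether or the benzylic positions.

Step 9
Reactants: 11 enal
Product: 12 (2E,6E)-2,6-dimethyl-9-[(2R)-2,8-dimethyl-6-(triisopropylsilyloxy)chroman-2-yl]nona-2,6-dienoic acid
Conditions: NaClO2, NaH2PO4, 2-methyl-2-butene, t-BuOH/H2O, rt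
Reagents that add atoms: sodium chlorite, [Na+].[O-]Cl=O
Why: Pinnick oxidation converts the enal to the acid without moving the alkene, and 2-methyl-2-butene traps the hypochlorous acid that would otherwise chlorinate the alkenes and the electron-rich arene.

Step 10
Reactants: 12 (E)-2-methyl-2-enoic acid
Product: 13 (2S,6E)-2,6-dimethyl-9-[(2R)-2,8-dimethyl-6-(triisopropylsilyloxy)chroman-2-yl]non-6-enoic acid
Conditions: Ru(OAc)2[(S)-H8-BINAP] (cat.), H2 (2–4 atm), MeOH, rt
Reagents that add atoms: none
Why: Carboxylate-directed asymmetric hydrogenation reduces only the conjugated C7'=C8' alkene, the (S)-ligand controlling the face of hydrogen delivery to set C8' as S, while the isolated C3'=C4' alkene cannot chelate and is left alone.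

Step 11
Reactants: 13 (S)-acid
Product: 15 (2S,6E)-N-methoxy-N,2,6-trimethyl-9-[(2R)-2,8-dimethyl-6-(triisopropylsilyloxy)chroman-2-yl]non-6-enamide, via acyl imidazolide 14 (not isolated)
Conditions: CDI, CH2Cl2, rt; then MeNH(OMe)·HCl
Reagents that add atoms: N,O-dimethylhydroxylamine hydrochloride, CNOC.Cl
Why: Weinreb amide formation through the acyl imidazolide runs under nearly neutral conditions that should not enolise C8'.

Step 12
Reactants: 16 prenyl bromide
Product: 17 (3-methylbut-2-en-1-yl) phenyl sulfone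
Conditions: PhSO2Na, DMF, rt
Reagents that add atoms: sodium benzenesulfinate, [Na+].[O-]S(=O)c1ccccc1
Why: SN2 alkylation of the sulfinate at sulfur by the primary allylic bromide gives the sulfone.

Step 13
Reactants: 17 prenyl phenyl sulfone; 15 Weinreb amide
Product: 19 (6S,10E)-2,6,10-trimethyl-4-(phenylsulfonyl)-13-[(2R)-2,8-dimethyl-6-(triisopropylsilyloxy)chroman-2-yl]trideca-2,10-dien-5-one (mixture of epimers at C4), via lithiated sulfone 18 (not isolated)
Conditions: n-BuLi, THF, −78 °C; then 15, −78 °C; aq. NH4Cl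
Reagents that add atoms: none
Why: Weinreb ketone synthesis in which the sulfonyl-stabilised allyl anion acylates at its α-carbon, the chelated tetrahedral intermediate prevents a second addition, and the anion is too weak a base to deprotonate C8'.

Step 14
Reactants: 19 β-keto sulfone
Product: 20 (6S,10E)-2,6,10-trimethyl-13-[(2R)-2,8-dimethyl-6-(triisopropylsilyloxy)chroman-2-yl]trideca-2,10-dien-5-one
Conditions: SmI2, THF/MeOH, −78 °C
Reagents that add atoms: none
Why: Reductive desulfonylation, in which electron transfer from SmI2 cleaves the C–S bond to a samarium dienolate that methanol should protonate kinetically at the α-carbon, leaving the C11'=C12' alkene out of conjugation.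

Step 15
Reactants: 20 silyl-protected ketone
Product: 21 (6S,10E)-13-[(2R)-6-hydroxy-2,8-dimethylchroman-2-yl]-2,6,10-trimethyltrideca-2,10-dien-5-one (target, 2R,8'S)
Conditions: TBAF, AcOH, THF, 0 °C
Reagents that add atoms: none
Why: Fluoride-mediated desilylation of the aryl silyl ether, buffered with acetic acid so that C8' is not epimerised and the β,γ-alkene does not migrate.

**Compound list**

1 | (2E,6E)-farnesol | CC(C)=CCC/C(C)=C/CC/C(C)=C/CO | starting material
2 | [(2R,3R)-3-methyl-3-[(3E)-4,8-dimethylnona-3,7-dien-1-yl]oxiran-2-yl]methanol | CC(C)=CCC/C(C)=C/CC[C@@]1(C)O[C@@H]1CO | intermediate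
3 | (3R,6E)-3,7,11-trimethyldodeca-6,10-diene-1,3-diol | CC(C)=CCC/C(C)=C/CC[C@@](C)(O)CCO | intermediate
4 | (3R,6E)-3-hydroxy-3,7,11-trimethyldodeca-6,10-dien-1-yl 4-methylbenzenesulfonate | CC(C)=CCC/C(C)=C/CC[C@@](C)(O)CCOS(=O)(=O)c1ccc(C)cc1 | intermediate
5 | (2R)-2-methyl-2-[(3E)-4,8-dimethylnona-3,7-dien-1-yl]oxetane | CC(C)=CCC/C(C)=C/CC[C@]1(C)CCO1 | intermediate
6 | 4-iodo-3-methylphenol | Cc1cc(O)ccc1I | starting material
7 | (4-iodo-3-methylphenoxy)triisopropylsilane | Cc1cc(O[Si](C(C)C)(C(C)C)C(C)C)ccc1I | intermediate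
8 | lithium (3R,6E)-1-iodo-3,7,11-trimethyldodeca-6,10-dien-3-olate | CC(C)=CCC/C(C)=C/CC[C@@](C)([O-])CCI.[Li+] | intermediate (not isolated)
9 | triisopropyl{[(2R)-2,8-dimethyl-2-[(3E)-4,8-dimethylnona-3,7-dien-1-yl]-3,4-dihydro-2H-chromen-6-yl]oxy}silane | CC(C)=CCC/C(C)=C/CC[C@]1(C)CCc2cc(O[Si](C(C)C)(C(C)C)C(C)C)cc(C)c2O1 | intermediate
10 | (2E,6E)-2,6-dimethyl-9-[(2R)-2,8-dimethyl-6-(triisopropylsilyloxy)chroman-2-yl]nona-2,6-dien-1-ol | OC/C(C)=C/CC/C(C)=C/CC[C@]1(C)CCc2cc(O[Si](C(C)C)(C(C)C)C(C)C)cc(C)c2O1 | intermediate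
11 | (2E,6E)-2,6-dimethyl-9-[(2R)-2,8-dimethyl-6-(triisopropylsilyloxy)chroman-2-yl]nona-2,6-dienal | O=C/C(C)=C/CC/C(C)=C/CC[C@]1(C)CCc2cc(O[Si](C(C)C)(C(C)C)C(C)C)cc(C)c2O1 | intermediate
12 | (2E,6E)-2,6-dimethyl-9-[(2R)-2,8-dimethyl-6-(triisopropylsilyloxy)chroman-2-yl]nona-2,6-dienoic acid | OC(=O)/C(C)=C/CC/C(C)=C/CC[C@]1(C)CCc2cc(O[Si](C(C)C)(C(C)C)C(C)C)cc(C)c2O1 | intermediate
13 | (2S,6E)-2,6-dimethyl-9-[(2R)-2,8-dimethyl-6-(triisopropylsilyloxy)chroman-2-yl]non-6-enoic acid | OC(=O)[C@@H](C)CCC/C(C)=C/CC[C@]1(C)CCc2cc(O[Si](C(C)C)(C(C)C)C(C)C)cc(C)c2O1 | intermediate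
14 | 1-{(2S,6E)-2,6-dimethyl-9-[(2R)-2,8-dimethyl-6-(triisopropylsilyloxy)chroman-2-yl]non-6-enoyl}imidazole | O=C(n3ccnc3)[C@@H](C)CCC/C(C)=C/CC[C@]1(C)CCc2cc(O[Si](C(C)C)(C(C)C)C(C)C)cc(C)c2O1 | intermediate (not isolated)
15 | (2S,6E)-N-methoxy-N,2,6-trimethyl-9-[(2R)-2,8-dimethyl-6-(triisopropylsilyloxy)chroman-2-yl]non-6-enamide | CON(C)C(=O)[C@@H](C)CCC/C(C)=C/CC[C@]1(C)CCc2cc(O[Si](C(C)C)(C(C)C)C(C)C)cc(C)c2O1 | intermediate
16 | prenyl bromide (1-bromo-3-methylbut-2-ene) | CC(C)=CCBr | starting material
17 | (3-methylbut-2-en-1-yl) phenyl sulfone | CC(C)=CCS(=O)(=O)c1ccccc1 | intermediate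
18 | [3-methyl-1-(phenylsulfonyl)but-2-en-1-yl]lithium | CC(C)=CC([Li])S(=O)(=O)c1ccccc1 | intermediate (not isolated)
19 | (6S,10E)-2,6,10-trimethyl-4-(phenylsulfonyl)-13-[(2R)-2,8-dimethyl-6-(triisopropylsilyloxy)chroman-2-yl]trideca-2,10-dien-5-one, epimers at C4 | CC(C)=CC(C(=O)[C@@H](C)CCC/C(C)=C/CC[C@]1(C)CCc2cc(O[Si](C(C)C)(C(C)C)C(C)C)cc(C)c2O1)S(=O)(=O)c3ccccc3 | intermediate
20 | (6S,10E)-2,6,10-trimethyl-13-[(2R)-2,8-dimethyl-6-(triisopropylsilyloxy)chroman-2-yl]trideca-2,10-dien-5-one | CC(C)=CCC(=O)[C@@H](C)CCC/C(C)=C/CC[C@]1(C)CCc2cc(O[Si](C(C)C)(C(C)C)C(C)C)cc(C)c2O1 | intermediate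
21 | (6S,10E)-13-[(2R)-6-hydroxy-2,8-dimethylchroman-2-yl]-2,6,10-trimethyltrideca-2,10-dien-5-one | CC(C)=CCC(=O)[C@@H](C)CCC/C(C)=C/CC[C@]1(C)CCc2cc(O)cc(C)c2O1 | target

**Step count**

Total: 15 steps. Longest linear sequence: 13 steps from farnesol (steps 1–4, 6–11, 13–15).

**Steps most likely to fail**

1. Step 6 (proposed new method). The oxetane may not be opened fast enough to intercept the palladacycle, so that norbornene-derived arenes or the reduced arene form instead. The alkylated arylpalladium may be protonated before C–O reductive elimination. The silyl ether may be cleaved by carbonate at 80 °C. The fallback uses known chemistry, with separate C–C and C–O bond formation; it sets out from oxetane 5 and rejoins at 9. Commercial 3-bromo-5-methylphenol would be chlorinated para to the hydroxyl (SO2Cl2, CH2Cl2) to 3-bromo-4-chloro-5-methylphenol F1 and silylated (TIPSCl, imidazole, DMF) to (3-bromo-4-chloro-5-methylphenoxy)triisopropylsilane F2. Bromine–lithium exchange (n-BuLi, THF, −95 °C), then 5 and BF3·OEt2, should open the oxetane at CH2 and give (3R,6E)-1-[2-chloro-3-methyl-5-(triisopropylsilyloxy)phenyl]-3,7,11-trimethyldodeca-6,10-dien-3-ol F3. Intramolecular palladium-catalysed aryl etherification of the tertiary alcohol (Buchwald–Hartwig C–O coupling; Pd(OAc)2, t-BuXPhos, Cs2CO3, toluene, 90 °C) then forms O1–C8a and gives 9, with C2 again untouched.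

2. Step 7. The oxidation may not discriminate between the terminal and the internal trisubstituted alkene, or may run on to mixtures of alcohol, enal and doubly oxidised material at partial conversion. The fallback replaces allylic oxidation by cleavage and olefination; it sets out from 9 and rejoins at 11. Terminal-selective bromohydrin formation (NBS, THF/H2O, 0 °C) would give (6E)-3-bromo-2,6-dimethyl-9-[(2R)-2,8-dimethyl-6-(triisopropylsilyloxy)chroman-2-yl]non-6-en-2-ol F4. Ring closure (K2CO3, MeOH, 0 °C) would give triisopropyl{[(2R)-2-[(3E)-6-(3,3-dimethyloxiran-2-yl)-4-methylhex-3-en-1-yl]-2,8-dimethylchroman-6-yl]oxy}silane F5. Periodic acid cleavage (HIO4, THF/H2O) would give (4E)-4-methyl-7-[(2R)-2,8-dimethyl-6-(triisopropylsilyloxy)chroman-2-yl]hept-4-enal F6. Wittig olefination with 2-(triphenylphosphoranylidene)propanal (toluene, 90 °C) should then return the (E)-enal 11.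

3. Step 14. The dienolate may be protonated at the γ-carbon, or the alkene may later migrate into conjugation, and enolisation towards C8' would erode its configuration. The fallback builds the prenyl group by metathesis instead of by sulfone chemistry; it sets out from Weinreb amide 15 and rejoins at 20, bypassing steps 13 and 14. Allylmagnesium bromide (THF, −78 °C) would give (5S,9E)-5,9-dimethyl-12-[(2R)-2,8-dimethyl-6-(triisopropylsilyloxy)chroman-2-yl]dodeca-1,9-dien-4-one F7. Cross-metathesis of its terminal vinyl group with excess 2-methyl-2-butene (second-generation Grubbs catalyst, CH2Cl2, 40 °C) should give 20, the trisubstituted C9=C10 alkene being inert.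

**Further compounds**

F1 | step 6 | 3-bromo-4-chloro-5-methylphenol | Cc1cc(O)cc(Br)c1Cl
F2 | step 6 | (3-bromo-4-chloro-5-methylphenoxy)triisopropylsilane | Cc1cc(O[Si](C(C)C)(C(C)C)C(C)C)cc(Br)c1Cl
F3 | step 6 | (3R,6E)-1-[2-chloro-3-methyl-5-(triisopropylsilyloxy)phenyl]-3,7,11-trimethyldodeca-6,10-dien-3-ol | CC(C)=CCC/C(C)=C/CC[C@@](C)(O)CCc1cc(O[Si](C(C)C)(C(C)C)C(C)C)cc(C)c1Cl
F4 | step 7 | (6E)-3-bromo-2,6-dimethyl-9-[(2R)-2,8-dimethyl-6-(triisopropylsilyloxy)chroman-2-yl]non-6-en-2-ol | CC(C)(O)C(Br)CC/C(C)=C/CC[C@]1(C)CCc2cc(O[Si](C(C)C)(C(C)C)C(C)C)cc(C)c2O1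
F5 | step 7 | triisopropyl{[(2R)-2-[(3E)-6-(3,3-dimethyloxiran-2-yl)-4-methylhex-3-en-1-yl]-2,8-dimethylchroman-6-yl]oxy}silane | CC3(C)OC3CC/C(C)=C/CC[C@]1(C)CCc2cc(O[Si](C(C)C)(C(C)C)C(C)C)cc(C)c2O1
F6 | step 7 | (4E)-4-methyl-7-[(2R)-2,8-dimethyl-6-(triisopropylsilyloxy)chroman-2-yl]hept-4-enal | O=CCC/C(C)=C/CC[C@]1(C)CCc2cc(O[Si](C(C)C)(C(C)C)C(C)C)cc(C)c2O1
F7 | step 14 | (5S,9E)-5,9-dimethyl-12-[(2R)-2,8-dimethyl-6-(triisopropylsilyloxy)chroman-2-yl]dodeca-1,9-dien-4-one | C=CCC(=O)[C@@H](C)CCC/C(C)=C/CC[C@]1(C)CCc2cc(O[Si](C(C)C)(C(C)C)C(C)C)cc(C)c2O1
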